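**Retrosynthetic overview**

1. Rings A (cyclohexane C1, C10–C14) and D (oxepane) are cut together at C12–C13 and C1–C14: an intramolecular Diels–Alder reaction of a 2-ethoxydiene C1=C10–C11(OEt)=C12 on dihydrofuran ring B with a vinyl ketone C13=C14–C15(=O) that is tethered through C16–O to C3.
2. Enabling feature: ring A carries oxygen on C11 and, 1,4 to it, C14, whose side chain C15–C16–O returns to C3 next to the fusion atoms C1/C2. Ring A is therefore the [4+2] adduct of an oxygenated diene and an enone that the ring D ether itself holds as tether; the C11 and C15 carbonyl groups then deliver C10–H, C11–OAc and the C17 and C20 methyl groups.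
3. Rings B and C (C2–O–C9 bridged oxonane) are cut together at C8–C9: oxonium ylide formation and [2,3]-shift ring expansion of a 2,6-cis tetrahydropyranyl diazoketone. C6–OMe and C7–H come from the resulting Z-C6=C7 alkene by hydrosilylation tethered to C3–O.
4. The tetrahydropyran comes from (S)-linalool (C1–C8, C18, C19 and the C3 stereocentre) by Shi epoxidation, epoxide-to-allylic-alcohol isomerization and palladium-catalysed alkoxycarbonylation (O–C2, C1–C10).
5. Ring order: temporary tetrahydropyran; then rings B and C in one step; then rings A and D in one step.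

Key step: step 14

Assumption: the target is made as drawn, (1S,2S,3S,6R,7R,9S,10R,11R,12R,14S,15R) in cladiellin numbering, which is used for all C-locants in the text (C17 = CH3 on C15, C18 = CH3 on C3, C19 = CH3 on C7, C20 = CH3 on C12); systematic names carry their own locants.

**Route**

Step 1
Reactants: 1 (S)-linalool
Product: 2 (3S)-3-(tert-butyldimethylsilyloxy)-3,7-dimethylocta-1,6-diene
Conditions: TBSOTf, 2,6-lutidine, CH2Cl2, 0 °C
Reagents that add atoms: tert-butyldimethylsilyl trifluoromethanesulfonate, CC(C)(C)[Si](C)(C)OS(=O)(=O)C(F)(F)F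
Why: O-silylation of the tertiary allylic alcohol masks C3–OH for the oxidation, carbonylation and carbenoid steps that follow, and no stereocentre is touched.

Step 2
Reactants: 2 silyl ether
Product: 3 tert-butyl({(3S)-5-[(2S)-3,3-dimethyloxiran-2-yl]-3-methylpent-1-en-3-yl}oxy)dimethylsilane
Conditions: L-fructose-derived Shi ketone (30 mol %), KHSO5 (as 2KHSO5·KHSO4·K2SO4), K2CO3, Bu4NHSO4, MeCN/CH2(OMe)2/aq. Na2B4O7 buffer, 0 °C
Reagents that add atoms: potassium peroxymonosulfate, [K+].[O-]S(=O)(=O)OO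
Why: Shi epoxidation attacks only the electron-rich trisubstituted C6=C7 alkene, and the catalyst enantiomer sets C6 as S independently of the remote C3 centre.

Step 3
Reactants: 3 epoxide
Product: 4 (3S,6S)-6-(tert-butyldimethylsilyloxy)-2,6-dimethylocta-1,7-dien-3-ol
Conditions: Et2Al(TMP) [from lithium 2,2,6,6-tetramethylpiperidide and Et2AlCl], toluene, 0 °C
Reagents that add atoms: none
Why: Aluminium-amide-mediated epoxide-to-allylic-alcohol isomerization (syn β-elimination of a methyl hydrogen) keeps the C6–O bond and its configuration and unveils the isopropenyl group needed for the later [2,3]-shift.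

Step 4
Reactants: 4 allylic alcohol
Product: 5 methyl 2-[(2S,3S,6S)-3-(tert-butyldimethylsilyloxy)-3-methyl-6-(prop-1-en-2-yl)oxan-2-yl]acetate
Conditions: PdCl2 (10 mol %), CuCl2, NaOAc, CO (1 atm), MeOH, rt
Reagents that add atoms: carbon monoxide, [C-]#[O+]; methanol, CO
Why: Palladium-catalysed intramolecular alkoxycarbonylation (6-exo oxypalladation of the vinyl group by C6–OH, CO insertion, methanolysis) forms O–C2 and C1–C10; the chair transition state with isopropenyl, C3-methyl and the new CH2 arm equatorial should give the 2,6-cis ring and so C2 as S.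

Step 5
Reactants: 5 methyl ester
Product: 6 2-[(2S,3S,6S)-3-(tert-butyldimethylsilyloxy)-3-methyl-6-(prop-1-en-2-yl)oxan-2-yl]acetic acid
Conditions: LiOH, THF/MeOH/H2O, rt; then aq. HCl to pH 4
Reagents that add atoms: lithium hydroxide, [Li+].[OH-]
Why: Saponification of the unhindered methyl ester leaves the tertiary silyl ether and all stereocentres untouched.

Step 6
Reactants: 6 acid
Product: 8 1-diazo-3-[(2S,3S,6S)-3-(tert-butyldimethylsilyloxy)-3-methyl-6-(prop-1-en-2-yl)oxan-2-yl]propan-2-one, via mixed anhydride 7 (not isolated)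
Conditions: i-BuOCOCl, Et3N, THF, −20 °C; then CH2N2 (Et2O solution, freshly generated from N-methyl-N-nitroso-p-toluenesulfonamide and KOH), 0 °C
Reagents that add atoms: diazomethane, C=[N+]=[N-]
Why: Acylation of diazomethane by the mixed carbonic anhydride (first stage of an Arndt–Eistert sequence) adds C9 as the carbenoid precursor under conditions that spare the silyl ether and both alkenes.

Step 7
Reactants: 8 diazoketone
Product: 10 (1S,2S,5Z,8S)-2-(tert-butyldimethylsilyloxy)-2,6-dimethyl-11-oxabicyclo[6.2.1]undec-5-en-9-one, via oxonium ylide 9 (not isolated)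
Conditions: Cu(hfacac)2 [Cu(CF3COCHCOCF3)2] (5 mol %), CH2Cl2, reflux, slow addition
Reagents that add atoms: none
Why: Copper carbenoid formation, attack of the ring oxygen to give the five-membered oxonium ylide and [2,3]-sigmatropic rearrangement through the isopropenyl group expand the tetrahydropyran by three atoms and form C8–C9 and rings B and C at once; C9 is fixed by the bridge, and the Z-alkene is expected from the 2,6-cis ylide with this catalyst.

Step 8
Reactants: 10 bicyclic ketone
Product: 11 (1S,2S,5Z,8S)-2-hydroxy-2,6-dimethyl-11-oxabicyclo[6.2.1]undec-5-en-9-one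
Conditions: HF·pyridine, pyridine, THF, 0 °C to rt
Reagents that add atoms: none
Why: Buffered fluoride desilylation frees the tertiary C3–OH without protonating the C6=C7 alkene or opening the β-alkoxy ketone.

Step 9
Reactants: 11 hydroxy ketone
Product: 14 (1S,2S,5R,6R,8S)-2,5-dihydroxy-2,6-dimethyl-11-oxabicyclo[6.2.1]undecan-9-one, via silyl ether 12 (not isolated), via silacycle 13 (not isolated)
Conditions: HMe2SiCl, Et3N, DMAP (cat.), CH2Cl2, 0 °C; then Pt2[(CH2=CHSiMe2)2O]3 (1 mol % Pt), toluene, 60 °C; then 30% H2O2, KF, KHCO3, THF/MeOH, rt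
Reagents that add atoms: hydrogen peroxide, OO
Why: Tethered platinum-catalysed hydrosilylation followed by Tamao–Fleming oxidation: silicon bound to C3–O can reach only the face of the Z-alkene cis to C3–O, adds Si to C6 and H to C7 in syn fashion (six-membered siloxane), and stereoretentive C–Si oxidation gives 6R (C–OH) and 7R (C–H).

Step 10
Reactants: 14 diol
Product: 15 (1S,2S,5R,6R,8S)-2-hydroxy-5-methoxy-2,6-dimethyl-11-oxabicyclo[6.2.1]undecan-9-one
Conditions: Me3OBF4, 1,8-bis(dimethylamino)naphthalene, CH2Cl2, 0 °C to rt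
Reagents that add atoms: trimethyloxonium tetrafluoroborate, C[O+](C)C.F[B-](F)(F)F
Why: Non-basic O-methylation with the oxonium salt should take the secondary C6–OH and leave the hindered tertiary C3–OH and the enolizable ketone alone.

Step 11
Reactants: 15 hydroxy methyl ether
Product: 16 ethyl 2-{[(1S,2S,5R,6R,8S)-5-methoxy-2,6-dimethyl-9-oxo-11-oxabicyclo[6.2.1]undecan-2-yl]oxy}acetate
Conditions: ethyl diazoacetate (slow addition), Rh2(OAc)4 (1 mol %), CH2Cl2, rt
Reagents that add atoms: ethyl diazoacetate, CCOC(=O)C=[N+]=[N-]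
Why: Rhodium carbenoid O–H insertion etherifies the tertiary alcohol under neutral conditions (no alkoxide next to the ketone) and attaches C16 and C15 of the future tether.

Step 12
Reactants: 16 keto ester
Product: 18 ethyl 2-{[(1S,2S,5R,6R,8S)-5-methoxy-2,6-dimethyl-9-(trifluoromethylsulfonyloxy)-11-oxabicyclo[6.2.1]undec-9-en-2-yl]oxy}acetate, via lithium enolate 17 (not isolated)
Conditions: LiN(SiMe3)2, THF, −78 °C; then PhNTf2, −78 to 0 °C
Reagents that add atoms: N-phenylbis(trifluoromethanesulfonimide), O=S(=O)(N(c1ccccc1)S(=O)(=O)C(F)(F)F)C(F)(F)F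
Why: Kinetic enolization of the ring ketone toward the C1 methylene (the C9 methine at the bridge and the less acidic ester are spared) and O-triflation give the C1=C10 enol triflate.

Step 13
Reactants: 18 enol triflate ester
Product: 20 1-{[(1S,2S,5R,6R,8S)-5-methoxy-2,6-dimethyl-9-(trifluoromethylsulfonyloxy)-11-oxabicyclo[6.2.1]undec-9-en-2-yl]oxy}but-3-en-2-one, via Weinreb amide 19 (not isolated)
Conditions: MeNHOMe·HCl, i-PrMgCl, THF, −20 °C; then CH2=CHMgBr, −20 to 0 °C; quench into cold 1 N HCl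
Reagents that add atoms: vinylmagnesium bromide, C=C[Mg]Br
Why: Magnesium-amide aminolysis of the ester to the Weinreb amide and Grignard addition, held at the ketone stage by the chelated tetrahedral adduct, install the dienophile C13=C14–C15=O; the acidic quench prevents conjugate addition of the released hydroxylamine.

Step 14
Reactants: 20 vinyl ketone enol triflate
Product: 22 tetracyclic enol ether ketone (1S,2S,3S,6R,7R,9S,14R; rings A to D closed; C10=C11 ethyl enol ether; C15 ketone in ring D; C12 and C13 are CH2; C6–OMe), via ethoxydiene 21 (not isolated)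
Conditions: tributyl(1-ethoxyvinyl)stannane, Pd(PPh3)4 (5 mol %), LiCl, BHT, THF (0.005 mol/L), 65 °C; then toluene, 90 °C if the cycloaddition is incomplete
Reagents that add atoms: tributyl(1-ethoxyvinyl)stannane, CCCC[Sn](CCCC)(CCCC)C(=C)OCC
Why: Oxidative addition of zerovalent palladium to the C10 enol triflate, transmetalation and reductive elimination (Stille coupling) give the 2-ethoxydiene C1=C10–C11(OEt)=C12, which then undergoes a thermal normal-demand intramolecular Diels–Alder reaction with the tethered vinyl ketone. The closest known reaction types are the intermolecular cycloaddition of 2-alkoxydienes with methyl vinyl ketone and the type 1 intramolecular Diels–Alder reaction that forms bicyclo[5.4.0]undecenes through a five-atom tether. Ring A is closed by the [4+2] cycloaddition itself (new bonds C12–C13 and C1–C14), and ring D (an oxepan-3-one) is closed by the same C1–C14 bond as the seven-membered tether ring, with the tether exo to the diene. C1 is set by approach to the dihydrofuran face opposite C3 and C8, the other face being covered by the C3–C8 bridge of ring C, and C14 is set by the tether, which can span C3 and C1 only in the exo orientation and so gives the trans A/D fusion. The step needs regioselectivity, which is matched (the nucleophilic diene terminus C12 meets the enone β-carbon C13 while the tether delivers C14 to C1), and intramolecular over intermolecular reaction, which high dilution and the reactive alkoxydiene–enone pair should secure.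

Step 15
Reactants: 22 tetracyclic enol ether ketone
Product: 23 C15-methylene tetracycle (1S,2S,3S,6R,7R,9S,14R; as 22 with C15=CH2 in place of C15=O)
Conditions: Cp2TiMe2, toluene/THF, 70 °C, dark
Reagents that add atoms: dimethyltitanocene, [CH3-].[CH3-].[Ti+4].c1cc[cH-]c1.c1cc[cH-]c1
Why: Petasis methylenation (non-basic titanium methylidene) converts the hindered, enolizable C15 ketone into the exocyclic alkene (C17) without epimerizing C14 or touching the enol ether.

Step 16
Reactants: 23 methylene enol ether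
Product: 24 C11 ketone (1S,2S,3S,6R,7R,9S,10R,14R; cis A/B fusion; C15=CH2; C12 is CH2)
Conditions: 1 N HCl, THF, 0 °C to rt; then K2CO3, MeOH, rt
Reagents that add atoms: water, O
Why: Acid hydrolysis of the enol ether and base equilibration of the only epimerizable centre: C10 should settle as the cis-fused hydroisobenzofuranone (H10 cis to H1), the stable arrangement with ring A on the convex face, since no C12 stereocentre is yet present to be lost.

Step 17
Reactants: 24 ketone
Product: 26 C12-methylene ketone (1S,2S,3S,6R,7R,9S,10R,14R; exocyclic methylene groups on C12 and C15), via Mannich base 25 (not isolated)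
Conditions: (CH2O)n, i-Pr2NH2+ CF3CO2−, CF3CO2H (10 mol %), THF, reflux
Reagents that add atoms: paraformaldehyde (as formaldehyde), C=O
Why: Mannich-type α-methylenation can end only at C12, because C10 lacks the second α-hydrogen needed for amine elimination; it adds C20 under buffered conditions that should leave the C15 methylene group alone.

Step 18
Reactants: 26 bis-methylene ketone
Product: 27 dimethyl ketone (1S,2S,3S,6R,7R,9S,10R,12R,14S,15R; C11 ketone)
Conditions: H2 (1 atm), RhCl(PPh3)3 (10 mol %), benzene/EtOH, rt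
Reagents that add atoms: none
Why: Homogeneous syn hydrogenation of both exocyclic methylene groups: at C12 hydrogen should come from the convex face, anti to the axial C10–C9 bond, to give the axial 12R methyl, and at C15 from the face flanked by the axial H14 and anti to C1, to give 15R.

Step 19
Reactants: 27 ketone
Product: 28 C11 alcohol (1S,2S,3S,6R,7R,9S,10S,11R,12R,14S,15R)
Conditions: NaBH4, CeCl3·7H2O, MeOH, −78 °C
Reagents that add atoms: none
Why: Luche reduction at low temperature: hydride should attack axially from the convex face, the other face being blocked by the axial C9 and C20 substituents on the two α-carbons, giving the equatorial 11R alcohol before C12 can epimerize.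

Step 20
Reactants: 28 alcohol
Product: 29 target CNP0289153.2
Conditions: Ac2O, DMAP, pyridine, CH2Cl2, rt
Reagents that add atoms: acetic anhydride, CC(=O)OC(C)=O
Why: DMAP-catalysed acetylation of the only free hydroxyl completes the target without touching a stereocentre.

**Compound list**

1 | (S)-linalool, (3S)-3,7-dimethylocta-1,6-dien-3-ol | CC(C)=CCC[C@@](C)(C=C)O | starting material
2 | (3S)-3-(tert-butyldimethylsilyloxy)-3,7-dimethylocta-1,6-diene | CC(C)=CCC[C@@](C)(C=C)O[Si](C)(C)C(C)(C)C | intermediate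
3 | tert-butyl({(3S)-5-[(2S)-3,3-dimethyloxiran-2-yl]-3-methylpent-1-en-3-yl}oxy)dimethylsilane | CC1(C)O[C@H]1CC[C@@](C)(C=C)O[Si](C)(C)C(C)(C)C | intermediate
4 | (3S,6S)-6-(tert-butyldimethylsilyloxy)-2,6-dimethylocta-1,7-dien-3-ol | C=C(C)[C@@H](O)CC[C@@](C)(C=C)O[Si](C)(C)C(C)(C)C | intermediate
5 | methyl 2-[(2S,3S,6S)-3-(tert-butyldimethylsilyloxy)-3-methyl-6-(prop-1-en-2-yl)oxan-2-yl]acetate | COC(=O)C[C@@H]1O[C@H](C(C)=C)CC[C@]1(C)O[Si](C)(C)C(C)(C)C | intermediate
6 | 2-[(2S,3S,6S)-3-(tert-butyldimethylsilyloxy)-3-methyl-6-(prop-1-en-2-yl)oxan-2-yl]acetic acid | OC(=O)C[C@@H]1O[C@H](C(C)=C)CC[C@]1(C)O[Si](C)(C)C(C)(C)C | intermediate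
7 | mixed isobutyl carbonic anhydride of 6 | CC(C)COC(=O)OC(=O)C[C@@H]1O[C@H](C(C)=C)CC[C@]1(C)O[Si](C)(C)C(C)(C)C | intermediate (not isolated)
8 | 1-diazo-3-[(2S,3S,6S)-3-(tert-butyldimethylsilyloxy)-3-methyl-6-(prop-1-en-2-yl)oxan-2-yl]propan-2-one | [N-]=[N+]=CC(=O)C[C@@H]1O[C@H](C(C)=C)CC[C@]1(C)O[Si](C)(C)C(C)(C)C | intermediate
9 | bicyclic oxonium ylide (ring oxygen bonded to C9; C9 carbanion next to the C10 ketone) | [CH-]1C(=O)C[C@@H]2[O+]1[C@H](C(C)=C)CC[C@]2(C)O[Si](C)(C)C(C)(C)C | intermediate (not isolated)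
10 | (1S,2S,5Z,8S)-2-(tert-butyldimethylsilyloxy)-2,6-dimethyl-11-oxabicyclo[6.2.1]undec-5-en-9-one | C/C1=C/CC[C@](C)(O[Si](C)(C)C(C)(C)C)[C@@H]2CC(=O)[C@H](C1)O2 | intermediate
11 | (1S,2S,5Z,8S)-2-hydroxy-2,6-dimethyl-11-oxabicyclo[6.2.1]undec-5-en-9-one | C/C1=C/CC[C@](C)(O)[C@@H]2CC(=O)[C@H](C1)O2 | intermediate
12 | (1S,2S,5Z,8S)-2-(dimethylsilyloxy)-2,6-dimethyl-11-oxabicyclo[6.2.1]undec-5-en-9-one | C/C1=C/CC[C@](C)(O[SiH](C)C)[C@@H]2CC(=O)[C@H](C1)O2 | intermediate (not isolated)
13 | silacycle (2S,3S,6R,7R,9S): six-membered C3–O–SiMe2–C6 ring, H on C7, C10 ketone | C[Si]3(C)[C@@H]1CC[C@](C)(O3)[C@@H]2CC(=O)[C@@H](O2)C[C@H]1C | intermediate (not isolated)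
14 | (1S,2S,5R,6R,8S)-2,5-dihydroxy-2,6-dimethyl-11-oxabicyclo[6.2.1]undecan-9-one | O[C@@H]1CC[C@](C)(O)[C@@H]2CC(=O)[C@@H](O2)C[C@H]1C | intermediate
15 | (1S,2S,5R,6R,8S)-2-hydroxy-5-methoxy-2,6-dimethyl-11-oxabicyclo[6.2.1]undecan-9-one | CO[C@@H]1CC[C@](C)(O)[C@@H]2CC(=O)[C@@H](O2)C[C@H]1C | intermediate
16 | ethyl 2-{[(1S,2S,5R,6R,8S)-5-methoxy-2,6-dimethyl-9-oxo-11-oxabicyclo[6.2.1]undecan-2-yl]oxy}acetate | CO[C@@H]1CC[C@](C)(OCC(=O)OCC)[C@@H]2CC(=O)[C@@H](O2)C[C@H]1C | intermediate
17 | lithium C1=C10 enolate of 16 | [Li+].CO[C@@H]1CC[C@](C)(OCC(=O)OCC)[C@@H]2C=C([O-])[C@@H](O2)C[C@H]1C | intermediate (not isolated)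
18 | ethyl 2-{[(1S,2S,5R,6R,8S)-5-methoxy-2,6-dimethyl-9-(trifluoromethylsulfonyloxy)-11-oxabicyclo[6.2.1]undec-9-en-2-yl]oxy}acetate | CO[C@@H]1CC[C@](C)(OCC(=O)OCC)[C@@H]2C=C(OS(=O)(=O)C(F)(F)F)[C@@H](O2)C[C@H]1C | intermediate
19 | N-methoxy-N-methyl-2-{[(1S,2S,5R,6R,8S)-5-methoxy-2,6-dimethyl-9-(trifluoromethylsulfonyloxy)-11-oxabicyclo[6.2.1]undec-9-en-2-yl]oxy}acetamide | CO[C@@H]1CC[C@](C)(OCC(=O)N(C)OC)[C@@H]2C=C(OS(=O)(=O)C(F)(F)F)[C@@H](O2)C[C@H]1C | intermediate (not isolated)
20 | 1-{[(1S,2S,5R,6R,8S)-5-methoxy-2,6-dimethyl-9-(trifluoromethylsulfonyloxy)-11-oxabicyclo[6.2.1]undec-9-en-2-yl]oxy}but-3-en-2-one | CO[C@@H]1CC[C@](C)(OCC(=O)C=C)[C@@H]2C=C(OS(=O)(=O)C(F)(F)F)[C@@H](O2)C[C@H]1C | intermediate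
21 | 1-{[(1S,2S,5R,6R,8S)-9-(1-ethoxyvinyl)-5-methoxy-2,6-dimethyl-11-oxabicyclo[6.2.1]undec-9-en-2-yl]oxy}but-3-en-2-one | CO[C@@H]1CC[C@](C)(OCC(=O)C=C)[C@@H]2C=C(C(=C)OCC)[C@@H](O2)C[C@H]1C | intermediate (not isolated)
22 | tetracyclic enol ether ketone (1S,2S,3S,6R,7R,9S,14R): C10=C11–OEt, C15 ketone, C6–OMe | CO[C@@H]1CC[C@]2(C)OCC(=O)[C@@H]3CCC(OCC)=C4[C@H]3[C@@H]2O[C@H]4C[C@H]1C | intermediate
23 | C15-methylene enol ether (1S,2S,3S,6R,7R,9S,14R) | CO[C@@H]1CC[C@]2(C)OCC(=C)[C@@H]3CCC(OCC)=C4[C@H]3[C@@H]2O[C@H]4C[C@H]1C | intermediate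
24 | C11 ketone with C15 methylene (1S,2S,3S,6R,7R,9S,10R,14R) | CO[C@@H]1CC[C@]2(C)OCC(=C)[C@@H]3CCC(=O)[C@@H]4[C@H]3[C@@H]2O[C@H]4C[C@H]1C | intermediate
25 | Mannich base: 24 with CH2N(i-Pr)2 on C12 (C12 epimers) | CO[C@@H]1CC[C@]2(C)OCC(=C)[C@@H]3CC(CN(C(C)C)C(C)C)C(=O)[C@@H]4[C@H]3[C@@H]2O[C@H]4C[C@H]1C | intermediate (not isolated)
26 | C12,C15-bis-methylene C11 ketone (1S,2S,3S,6R,7R,9S,10R,14R) | CO[C@@H]1CC[C@]2(C)OCC(=C)[C@@H]3CC(=C)C(=O)[C@@H]4[C@H]3[C@@H]2O[C@H]4C[C@H]1C | intermediate
27 | C11 ketone with both methyl groups (1S,2S,3S,6R,7R,9S,10R,12R,14S,15R) | CO[C@@H]1CC[C@]2(C)OC[C@H](C)[C@@H]3C[C@@H](C)C(=O)[C@@H]4[C@H]3[C@@H]2O[C@H]4C[C@H]1C | intermediate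
28 | C11 alcohol (1S,2S,3S,6R,7R,9S,10S,11R,12R,14S,15R) | CO[C@@H]1CC[C@]2(C)OC[C@H](C)[C@@H]3C[C@@H](C)[C@@H](O)[C@@H]4[C@H]3[C@@H]2O[C@H]4C[C@H]1C | intermediate
29 | CNP0289153.2, the C11 acetate (1S,2S,3S,6R,7R,9S,10R,11R,12R,14S,15R) | CO[C@@H]1CC[C@]2(C)OC[C@H](C)[C@@H]3C[C@@H](C)[C@@H](OC(C)=O)[C@@H]4[C@H]3[C@@H]2O[C@H]4C[C@H]1C | target

**Totals**

Total step count: 20. Longest linear sequence: 20 steps, from 1.

**Steps most likely to fail**

Step 14 (Stille coupling and intramolecular Diels–Alder reaction). The seven-membered tether ring may close too slowly, so that the alkoxydiene is lost to hydrolysis, vinyl ketone polymerization or intermolecular cycloaddition, or the dienophile may reach C1 with poor facial selectivity. The fallback makes ring A by an intermolecular cycloaddition and closes ring D afterwards by etherification; it sets out from 15 and comes back at 27. Double deprotonation (LiN(SiMe3)2, 2.2 equiv) and PhNTf2 should give the hydroxy enol triflate F1. Stille coupling with tributyl(1-ethoxyvinyl)stannane (Pd(PPh3)4, LiCl) should give the hydroxy ethoxydiene F2. Diels–Alder reaction with methyl vinyl ketone on the open face, followed by equilibration at C14 (K2CO3, MeOH), should give the C14-acetyl enol ether F3. Wittig methylenation (Ph3P=CH2) gives the isopropenyl enol ether F4. Hydroboration–oxidation (9-borabicyclo[3.3.1]nonane; then NaOH, H2O2) gives the C16 primary alcohol F5, with C15 set by attack anti to the ring. Hydrolysis and C10 equilibration as in step 16 give the keto diol F6. Tf2O and 2,6-lutidine form the primary triflate F7, which is not isolated and is displaced by the C3 hydroxyl to give the oxepane ketone F8. α-Methylenation as in step 17 gives the C12-methylene ketone F9, and hydrogenation as in step 18 returns to 27.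

Step 9 (tethered hydrosilylation and oxidation). The transannular Si–H addition may be slow, platinum hydride may isomerize the Z-alkene, or silicon may add at C7. The fallback uses an epoxide rearrangement instead; it sets out from 10 and comes back at 18. Enolization and triflation as in step 12 give the silyl ether enol triflate F10. Dimethyldioxirane should epoxidize the exposed face of C6=C7 to give the epoxide F11. Meinwald rearrangement (BF3·OEt2, CH2Cl2, −78 °C) moves the C6 hydrogen to C7 with inversion and should give the C6 ketone F12 with the 7R methyl group. NaBH4 attack from the exposed face should give the 6R alcohol F13. Methylation as in step 10 gives the methyl ether F14. HF·pyridine then gives the hydroxy enol triflate F1, and O–H insertion as in step 11 returns to 18.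

Step 18 (double hydrogenation). Facial selectivity may be poor at C12, where the wanted axial methyl group is the less stable epimer, or at C15, and the exocyclic alkenes may migrate into the rings. The fallback sets C12 by conjugate reduction and kinetic protonation; it sets out from 26 and comes back at 27. LiBH(s-Bu)3 (1 equiv, THF, −78 °C) adds hydride to the C12 methylene and gives the lithium enolate F15. Protonation at −78 °C with 2,6-di-tert-butyl-4-methylphenol from the convex face should give the 12R ketone F16, which still carries the C15 methylene. Hydrogenation of that alkene (H2, RhCl(PPh3)3) returns to 27; a failure at C15 alone is covered by the fallback to step 14, which sets C15 by hydroboration.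

Further compounds
F1 | step 14 | hydroxy enol triflate (15 with C1=C10–OTf) | CO[C@@H]1CC[C@](C)(O)[C@@H]2C=C(OS(=O)(=O)C(F)(F)F)[C@@H](O2)C[C@H]1C
F2 | step 14 | hydroxy ethoxydiene | CO[C@@H]1CC[C@](C)(O)[C@@H]2C=C(C(=C)OCC)[C@@H](O2)C[C@H]1C
F3 | step 14 | C14-acetyl enol ether (rings A, B, C; C3–OH free) | CO[C@@H]1CC[C@](C)(O)[C@@H]2[C@H]3[C@H](C(C)=O)CCC(OCC)=C3[C@@H](O2)C[C@H]1C
F4 | step 14 | isopropenyl enol ether | CO[C@@H]1CC[C@](C)(O)[C@@H]2[C@H]3[C@H](C(C)=C)CCC(OCC)=C3[C@@H](O2)C[C@H]1C
F5 | step 14 | C16 primary alcohol (15R) enol ether | CO[C@@H]1CC[C@](C)(O)[C@@H]2[C@H]3[C@H]([C@@H](C)CO)CCC(OCC)=C3[C@@H](O2)C[C@H]1C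
F6 | step 14 | keto diol (C11 ketone, cis A/B fusion) | CO[C@@H]1CC[C@](C)(O)[C@@H]2[C@H]3[C@H]([C@@H](C)CO)CCC(=O)[C@H]3[C@@H](O2)C[C@H]1C
F7 | step 14 | primary triflate (not isolated) | CO[C@@H]1CC[C@](C)(O)[C@@H]2[C@H]3[C@H]([C@@H](C)COS(=O)(=O)C(F)(F)F)CCC(=O)[C@H]3[C@@H](O2)C[C@H]1C
F8 | step 14 | oxepane ketone (C15 methyl, C12 is CH2) | CO[C@@H]1CC[C@]2(C)OC[C@H](C)[C@@H]3CCC(=O)[C@@H]4[C@H]3[C@@H]2O[C@H]4C[C@H]1C
F9 | step 14 | C12-methylene ketone (C15 methyl) | CO[C@@H]1CC[C@]2(C)OC[C@H](C)[C@@H]3CC(=C)C(=O)[C@@H]4[C@H]3[C@@H]2O[C@H]4C[C@H]1C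
F10 | step 9 | silyl ether enol triflate (10 with C1=C10–OTf) | C/C1=C/CC[C@](C)(O[Si](C)(C)C(C)(C)C)[C@@H]2C=C(OS(=O)(=O)C(F)(F)F)[C@H](C1)O2
F11 | step 9 | C6–C7 epoxide (6S,7R; oxygen on the face opposite C3–O) | C[C@@]12C[C@@H]3O[C@@H](C=C3OS(=O)(=O)C(F)(F)F)[C@@](C)(O[Si](C)(C)C(C)(C)C)CC[C@@H]1O2
F12 | step 9 | C6 ketone (7R methyl) | O=C1CC[C@](C)(O[Si](C)(C)C(C)(C)C)[C@@H]2C=C(OS(=O)(=O)C(F)(F)F)[C@@H](O2)C[C@H]1C
F13 | step 9 | 6R alcohol | O[C@@H]1CC[C@](C)(O[Si](C)(C)C(C)(C)C)[C@@H]2C=C(OS(=O)(=O)C(F)(F)F)[C@@H](O2)C[C@H]1C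
F14 | step 9 | C6 methyl ether, C3 silyl ether | CO[C@@H]1CC[C@](C)(O[Si](C)(C)C(C)(C)C)[C@@H]2C=C(OS(=O)(=O)C(F)(F)F)[C@@H](O2)C[C@H]1C
F15 | step 18 | lithium C11=C12 enolate (C15 methylene) | [Li+].CO[C@@H]1CC[C@]2(C)OCC(=C)[C@@H]3CC(C)=C([O-])[C@@H]4[C@H]3[C@@H]2O[C@H]4C[C@H]1C
F16 | step 18 | 12R-methyl ketone (C15 methylene) | CO[C@@H]1CC[C@]2(C)OCC(=C)[C@@H]3C[C@@H](C)C(=O)[C@@H]4[C@H]3[C@@H]2O[C@H]4C[C@H]1C
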